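**Retrosynthetic overview**
- Feature: ring A (C4a, C5, C6, C7, C8, C8a) is an acylphloroglucinol-type polyketide ring. Its edge O1–C8a=C4a–C4(=O) is also the vinylogous ester of ring C. Cutting C4a–C5 leads back to a 2-aryl-2,3-dihydro-4-pyranone that carries the chain C8H(OSi)–C7(=O)–C6H2–C5O2Me on C8a.
- C8a–C8: the whole chain, O8 included, is added as a 4-silyloxy-1,3-bis(silyloxy)diene (from methyl glycolate and methyl acetate) to the 6-unsubstituted pyranone by Mukaiyama–Michael addition. Saegusa–Ito oxidation then restores the enone. Enolate acylation at C8 is avoided because bases take H3 of such pyranones, next to C2.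
- C2–C3 and O1–C8a: ring C and the (2S) centre come from an (S)-BINOL/Ti(OiPr)4-catalysed aldol–cyclisation of the B-ring aldehyde with 1-methoxy-3-silyloxybutadiene. The aldehyde comes from 3-bromo-4-hydroxybenzaldehyde by Negishi coupling.
- Order of rings: B (bought), C (step 4), A (step 11). Buffered fluoride then frees O8 and O4'.

Key step: step 11

Assumption: the complex made from (S)-BINOL and Ti(OiPr)4 is taken to expose the Si face of the aromatic aldehyde, as it does in allylation and enol silane additions to benzaldehyde; if the assay of the pyranone shows the opposite sense, (R)-BINOL is used and nothing else changes.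

**Step 1**
Reactants: 1 3-bromo-4-hydroxybenzaldehyde
Product: 2 3-bromo-4-(triisopropylsilyloxy)benzaldehyde
Conditions: TIPSCl (1.2 equiv), imidazole (2.5 equiv), DMF, 0 °C to rt
Reagents that add atoms: triisopropylsilyl chloride, CC(C)[Si](Cl)(C(C)C)C(C)C
Why: Imidazole-promoted O-silylation of a phenol, with the bulky TIPS group chosen because this aryl ether has to outlast the alkoxide of step 11.

**Step 2**
Reactants: 3 4-bromo-2-methylbut-1-ene
Product: 4 (3-methylbut-3-enyl)zinc bromide (THF solution, titrated and used as such)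
Conditions: Zn dust (1.5 equiv), LiCl (1.5 equiv), THF, 50 °C
Reagents that add atoms: zinc, [Zn]
Why: LiCl-accelerated direct zinc insertion into a primary alkyl bromide should give an organozinc halide mild enough to tolerate the aldehyde of its coupling partner.

**Step 3**
Reactants: 2 3-bromo-4-(triisopropylsilyloxy)benzaldehyde; 4 (3-methylbut-3-enyl)zinc bromide
Product: 5 3-(3-methylbut-3-enyl)-4-(triisopropylsilyloxy)benzaldehyde
Conditions: 4 (1.3 equiv), Pd(OAc)2 (2 mol %), SPhos (4 mol %), THF, rt
Reagents that add atoms: none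
Why: Negishi coupling of a primary alkylzinc halide with an ortho-substituted aryl bromide, in which the electron-rich biaryl phosphine should make reductive elimination faster than β-hydride elimination and the zinc reagent should leave the formyl group alone.

**Step 4**
Reactants: 5 3-(3-methylbut-3-enyl)-4-(triisopropylsilyloxy)benzaldehyde; 6 (E)-1-methoxy-3-(trimethylsilyloxy)buta-1,3-diene
Product: 8 (2S)-2-[3-(3-methylbut-3-enyl)-4-(triisopropylsilyloxy)phenyl]-2,3-dihydro-4H-pyran-4-one, via silylated aldol adduct 7 (not isolated)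
Conditions: (S)-BINOL (20 mol %), Ti(OiPr)4 (10 mol %), 4 Å MS, Et2O, −20 °C; then CF3CO2H (0.3 equiv), CH2Cl2, 0 °C
Reagents that add atoms: none
Why: Catalytic asymmetric Mukaiyama aldol addition followed by acid-induced oxa-Michael addition and elimination (formal hetero-Diels–Alder reaction), in which the chiral titanium binaphtholate shields the Re face of the aldehyde so that the diene terminus adds to the Si face and C2 is set as S.

**Step 5**
Reactants: 9 methyl glycolate
Product: 10 methyl (tert-butyldimethylsilyloxy)acetate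
Conditions: TBSCl (1.1 equiv), imidazole (2.2 equiv), CH2Cl2, rt
Reagents that add atoms: tert-butyldimethylsilyl chloride, CC(C)(C)[Si](C)(C)Cl
Why: Routine O-silylation of a primary alcohol, which places on the future O8 the group that must keep this oxygen from lactonising in step 11.

**Step 6**
Reactants: 10 methyl (tert-butyldimethylsilyloxy)acetate; 11 methyl acetate
Product: 13 methyl 4-(tert-butyldimethylsilyloxy)-3-oxobutanoate, via lithium enolate of methyl acetate 12 (not isolated)
Conditions: 11 (2.5 equiv), LiN(iPr)2 (2.6 equiv), THF, −78 °C; then 10, −78 to −40 °C; AcOH quench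
Reagents that add atoms: none
Why: Crossed Claisen condensation in which the pre-formed acetate enolate, used in excess, attacks the more electrophilic α-silyloxy ester and the product is stored as its enolate until the quench.

**Step 7**
Reactants: 13 methyl 4-(tert-butyldimethylsilyloxy)-3-oxobutanoate
Product: 14 methyl 4-(tert-butyldimethylsilyloxy)-3-(trimethylsilyloxy)but-2-enoate (E/Z mixture)
Conditions: TMSCl (1.5 equiv), Et3N (1.6 equiv), toluene, rt
Reagents that add atoms: trimethylsilyl chloride, C[Si](C)(C)Cl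
Why: Amine-mediated O-silylation of the β-keto ester enol should give the conjugated enol silane and leave the CH2OTBS group as the only acidic site for step 8.

**Step 8**
Reactants: 14 methyl 4-(tert-butyldimethylsilyloxy)-3-(trimethylsilyloxy)but-2-enoate
Product: 16 4-(tert-butyldimethylsilyloxy)-1-methoxy-1,3-bis(trimethylsilyloxy)buta-1,3-diene (isomer mixture), via lithium dienolate 15 (not isolated)
Conditions: LiN(iPr)2 (1.2 equiv), THF, −78 °C; TMSCl (1.3 equiv), −78 °C to rt; hexane, filtration under argon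
Reagents that add atoms: trimethylsilyl chloride, C[Si](C)(C)Cl
Why: γ-Deprotonation of the β-silyloxy enoate and O-silylation of the dienolate is the standard second stage in the preparation of 1,3-bis(silyloxy)-1,3-dienes.

**Step 9**
Reactants: 8 (2S)-2-[3-(3-methylbut-3-enyl)-4-(triisopropylsilyloxy)phenyl]-2,3-dihydro-4H-pyran-4-one; 16 4-(tert-butyldimethylsilyloxy)-1-methoxy-1,3-bis(trimethylsilyloxy)buta-1,3-diene
Product: 17 methyl 4-(tert-butyldimethylsilyloxy)-4-{(6S)-6-[3-(3-methylbut-3-enyl)-4-(triisopropylsilyloxy)phenyl]-4-(trimethylsilyloxy)-5,6-dihydro-2H-pyran-2-yl}-3-(trimethylsilyloxy)but-2-enoate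
Conditions: 16 (1.5 equiv), TMSOTf (15 mol %), CH2Cl2, −78 °C; Et3N quench, cold aq. NaHCO3
Reagents that add atoms: none
Why: Vinylogous Mukaiyama–Michael addition in which TMSOTf turns the pyranone into a 4-silyloxy oxocarbenium ion that the diene attacks at C8a through its terminus C8, the silyl group ending on O4 so that the enol silane marks C4a for step 10, while the new centres at C8a (expected trans to the aryl group by axial attack) and C8 (mixture) are erased in steps 10 and 11.

**Step 10**
Reactants: 17 the bis(enol silane) adduct of step 9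
Product: 19 methyl 4-(tert-butyldimethylsilyloxy)-4-{(2S)-2-[3-(3-methylbut-3-enyl)-4-(triisopropylsilyloxy)phenyl]-4-oxo-2,3-dihydro-4H-pyran-6-yl}-3-oxobutanoate (C8 epimers), via C7 enol silane 18 (not isolated)
Conditions: Pd(OAc)2 (1.1 equiv), MeCN, rt; filtration; then aq. citric acid, THF, 0 °C
Reagents that add atoms: none
Why: Saegusa–Ito oxidation, in which Pd(OAc)2 exchanges the more electron-rich C4 enol silane for a palladium enolate bound at C4a whose only β-hydrogen is H8a, so that β-hydride elimination restores the C4a=C8a enone regiospecifically and the mild acid wash hydrolyses the remaining β-silyloxyacrylate to the β-keto ester.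

**Step 11**
Reactants: 19 the dihydropyranone β-keto ester of step 10
Product: 21 (2S)-8-(tert-butyldimethylsilyloxy)-5,7-dihydroxy-2-[3-(3-methylbut-3-enyl)-4-(triisopropylsilyloxy)phenyl]chroman-4-one, via cyclohexenedione tautomer 20 (not isolated)
Conditions: Mg(OMe)2 (3 equiv), THF–MeOH 4:1, argon, 0 to 40 °C; AcOH quench at 0 °C
Reagents that add atoms: none
Why: Proposed new method: Mg(OMe)2 first parks the substrate as the chelated C5/C7 β-keto ester enolate, but proton exchange in the methanolic medium also populates the anion formed by loss of H8, a cross-conjugated dienolate with charge on O7, O4 and C4a; C4a adds to the magnesium-bound ester carbonyl C5, methoxide leaves, and 20 enolises twice (H4a to O5, H6 to O7) to the arene, which makes the sequence irreversible. The closest known reaction type is the biomimetic Claisen cyclisation of 3,5,7-triketo esters and of their pyrone-masked forms to acylphloroglucinols with magnesium or potassium bases; what has not been shown is a 2,3-dihydro-4-pyranone, an O-alkylated β-diketone that cannot form a diketonate, as the carbon nucleophile. Ring A closes in a 6-(enolexo)-exo-trig mode, the C4a=C4–O enolate bond lying outside the new ring and the ester C=O being exocyclic. No stereocentre is made, since C8 becomes trigonal and C2 is only carried along. The step needs C-acylation at C4a over aldol, lactonisation and regioisomeric channels: ring C holds C4 and C8 trans across C4a=C8a so that C6 cannot reach the C4 carbonyl, the TBS group keeps O8 from closing a tetronate on C5, and O1 already sits on C8a so that only the 5,7,8-pattern can arise. Loss of H3 with E1cB cleavage of C2–O1 (racemisation) should be held back because substrate and product are already anions under a base too weak to deprotonate them again, and because the TIPS ether denies any push from a 4'-phenoxide.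

**Step 12**
Reactants: 21 the bis-silylated flavanone of step 11
Product: 22 (2S)-5,7,8-trihydroxy-2-[4-hydroxy-3-(3-methylbut-3-enyl)phenyl]chroman-4-one (CNP0293707.1)
Conditions: Bu4NF (2.5 equiv), AcOH (3 equiv), THF, argon, 0 °C
Reagents that add atoms: none
Why: Fluoride-induced cleavage of the two aryl silyl ethers, with acetic acid keeping all phenols protonated so that neither phenoxide-driven opening of the C2–O1 bond nor air oxidation of the 5,7,8-trihydroxyarene should set in.

**Compound list**
1 | 3-bromo-4-hydroxybenzaldehyde | O=Cc1ccc(O)c(Br)c1 | starting material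
2 | 3-bromo-4-(triisopropylsilyloxy)benzaldehyde | O=Cc1ccc(O[Si](C(C)C)(C(C)C)C(C)C)c(Br)c1 | intermediate
3 | 4-bromo-2-methylbut-1-ene | C=C(C)CCBr | starting material
4 | (3-methylbut-3-enyl)zinc bromide | C=C(C)CC[Zn]Br | intermediate
5 | 3-(3-methylbut-3-enyl)-4-(triisopropylsilyloxy)benzaldehyde | C=C(C)CCc1cc(C=O)ccc1O[Si](C(C)C)(C(C)C)C(C)C | intermediate
6 | (E)-1-methoxy-3-(trimethylsilyloxy)buta-1,3-diene | CO/C=C/C(=C)O[Si](C)(C)C | starting material
7 | (1E,5S)-1-methoxy-5-[3-(3-methylbut-3-enyl)-4-(triisopropylsilyloxy)phenyl]-5-(trimethylsilyloxy)pent-1-en-3-one | C=C(C)CCc1cc([C@@H](O[Si](C)(C)C)CC(=O)/C=C/OC)ccc1O[Si](C(C)C)(C(C)C)C(C)C | intermediate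
8 | (2S)-2-[3-(3-methylbut-3-enyl)-4-(triisopropylsilyloxy)phenyl]-2,3-dihydro-4H-pyran-4-one | C=C(C)CCc1cc([C@@H]2CC(=O)C=CO2)ccc1O[Si](C(C)C)(C(C)C)C(C)C | intermediate
9 | methyl glycolate | COC(=O)CO | starting material
10 | methyl (tert-butyldimethylsilyloxy)acetate | COC(=O)CO[Si](C)(C)C(C)(C)C | intermediate
11 | methyl acetate | COC(C)=O | starting material
12 | lithium enolate of methyl acetate | C=C(OC)O[Li] | intermediate
13 | methyl 4-(tert-butyldimethylsilyloxy)-3-oxobutanoate | COC(=O)CC(=O)CO[Si](C)(C)C(C)(C)C | intermediate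
14 | methyl 4-(tert-butyldimethylsilyloxy)-3-(trimethylsilyloxy)but-2-enoate (E/Z mixture) | COC(=O)C=C(CO[Si](C)(C)C(C)(C)C)O[Si](C)(C)C | intermediate
15 | lithium dienolate of 14 | COC(O[Li])=CC(O[Si](C)(C)C)=CO[Si](C)(C)C(C)(C)C | intermediate
16 | 4-(tert-butyldimethylsilyloxy)-1-methoxy-1,3-bis(trimethylsilyloxy)buta-1,3-diene (isomer mixture) | COC(O[Si](C)(C)C)=CC(O[Si](C)(C)C)=CO[Si](C)(C)C(C)(C)C | intermediate
17 | methyl 4-(tert-butyldimethylsilyloxy)-4-{(6S)-6-[3-(3-methylbut-3-enyl)-4-(triisopropylsilyloxy)phenyl]-4-(trimethylsilyloxy)-5,6-dihydro-2H-pyran-2-yl}-3-(trimethylsilyloxy)but-2-enoate (C8a and C8 not defined, both erased later) | C=C(C)CCc1cc([C@@H]2CC(O[Si](C)(C)C)=CC(C(O[Si](C)(C)C(C)(C)C)C(O[Si](C)(C)C)=CC(=O)OC)O2)ccc1O[Si](C(C)C)(C(C)C)C(C)C | intermediate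
18 | methyl 4-(tert-butyldimethylsilyloxy)-4-{(2S)-2-[3-(3-methylbut-3-enyl)-4-(triisopropylsilyloxy)phenyl]-4-oxo-2,3-dihydro-4H-pyran-6-yl}-3-(trimethylsilyloxy)but-2-enoate | C=C(C)CCc1cc([C@@H]2CC(=O)C=C(C(O[Si](C)(C)C(C)(C)C)C(O[Si](C)(C)C)=CC(=O)OC)O2)ccc1O[Si](C(C)C)(C(C)C)C(C)C | intermediate
19 | methyl 4-(tert-butyldimethylsilyloxy)-4-{(2S)-2-[3-(3-methylbut-3-enyl)-4-(triisopropylsilyloxy)phenyl]-4-oxo-2,3-dihydro-4H-pyran-6-yl}-3-oxobutanoate (C8 epimers) | C=C(C)CCc1cc([C@@H]2CC(=O)C=C(C(O[Si](C)(C)C(C)(C)C)C(=O)CC(=O)OC)O2)ccc1O[Si](C(C)C)(C(C)C)C(C)C | intermediate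
20 | (2S)-8-(tert-butyldimethylsilyloxy)-2-[3-(3-methylbut-3-enyl)-4-(triisopropylsilyloxy)phenyl]-2,3,4a,6-tetrahydrochromene-4,5,7-trione (C4a not defined) | C=C(C)CCc1cc([C@@H]2CC(=O)C3C(=O)CC(=O)C(O[Si](C)(C)C(C)(C)C)=C3O2)ccc1O[Si](C(C)C)(C(C)C)C(C)C | intermediate
21 | (2S)-8-(tert-butyldimethylsilyloxy)-5,7-dihydroxy-2-[3-(3-methylbut-3-enyl)-4-(triisopropylsilyloxy)phenyl]chroman-4-one | C=C(C)CCc1cc([C@@H]2CC(=O)c3c(O)cc(O)c(O[Si](C)(C)C(C)(C)C)c3O2)ccc1O[Si](C(C)C)(C(C)C)C(C)C | intermediate
22 | (2S)-5,7,8-trihydroxy-2-[4-hydroxy-3-(3-methylbut-3-enyl)phenyl]chroman-4-one | C=C(C)CCc1cc([C@@H]2CC(=O)c3c(O)cc(O)c(O)c3O2)ccc1O | target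

**Step count**
Total step count: 12.
Longest linear sequence: 8 steps (steps 5 to 12, from methyl glycolate). The B-ring branch from 1 runs through 7 steps.

**Steps most likely to fail**

*Step 11.* Several things may go wrong.
- The chelated β-keto ester enolate may act as a sink, so that the ester is never attacked.
- Methoxide may exchange with O1 at C8a.
- Loss of H3 may open ring C and erode the configuration at C2.
- The TBS group may wander from O8 to O7 in the phenoxide. This would be harmless, because both isomers converge in step 12.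

The fallback uses known chemistry and buys ring A instead of folding it. It sets out from organozinc 4 and comes back at target 22. Commercial 4-bromo-2-iodophenol is silylated (TIPSCl, imidazole) to (4-bromo-2-iodophenoxy)triisopropylsilane F1. F1 couples with 4 at the C–I bond (PdCl2(dppf), THF, rt) to give [4-bromo-2-(3-methylbut-3-enyl)phenoxy]triisopropylsilane F2. Miyaura borylation (bis(pinacolato)diboron, PdCl2(dppf), KOAc, dioxane, 80 °C) gives triisopropyl[2-(3-methylbut-3-enyl)-4-(4,4,5,5-tetramethyl-1,3,2-dioxaborolan-2-yl)phenoxy]silane F3. NaIO4/NH4OAc in aqueous acetone then frees [3-(3-methylbut-3-enyl)-4-(triisopropylsilyloxy)phenyl]boronic acid F4.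

In parallel, commercial 2'-hydroxy-3',4',6'-trimethoxyacetophenone and DMF dimethyl acetal give (E)-3-(dimethylamino)-1-(2-hydroxy-3,4,6-trimethoxyphenyl)prop-2-en-1-one F5. HCl closes it to 5,7,8-trimethoxychromen-4-one F6. BBr3 gives 5,7,8-trihydroxychromen-4-one F7, and TBSOTf/2,6-lutidine gives 5,7,8-tris(tert-butyldimethylsilyloxy)chromen-4-one F8.

The palladium-catalysed asymmetric conjugate addition of arylboronic acids to chromones then joins F4 and F8. The conditions are Pd(OCOCF3)2, the t-BuPyOx ligand antipode that delivers the aryl group to the face giving 2S, NH4PF6, H2O, ClCH2CH2Cl, 60 °C. The product is (2S)-5,7,8-tris(tert-butyldimethylsilyloxy)-2-[3-(3-methylbut-3-enyl)-4-(triisopropylsilyloxy)phenyl]chroman-4-one F9. Bu4NF/AcOH as in step 12 gives 22.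

*Step 9.* The hindered, doubly oxygenated terminus C8 of diene 16 may add too slowly. Attack through C6, desilylation of the diene by the Lewis acid, or ionisation of the benzylic C2–O1 bond could then take over.

The fallback sets out from 8 and comes back at 19, and it builds the chain in two pieces. Commercial (tert-butyldimethylsilyloxy)acetaldehyde with TBSOTf/Et3N gives (Z)-1,2-bis(tert-butyldimethylsilyloxy)ethene F10, a small symmetrical enol silane that offers no regiochemical choice. Its TBSOTf-catalysed Mukaiyama–Michael addition to 8 (CH2Cl2, −78 °C) gives 2-(tert-butyldimethylsilyloxy)-2-{(6S)-4-(tert-butyldimethylsilyloxy)-6-[3-(3-methylbut-3-enyl)-4-(triisopropylsilyloxy)phenyl]-5,6-dihydro-2H-pyran-2-yl}acetaldehyde F11, which carries a sturdier enol silane on O4. Roskamp homologation (methyl diazoacetate, SnCl2, CH2Cl2, rt) turns the aldehyde into methyl 4-(tert-butyldimethylsilyloxy)-4-{(6S)-4-(tert-butyldimethylsilyloxy)-6-[3-(3-methylbut-3-enyl)-4-(triisopropylsilyloxy)phenyl]-5,6-dihydro-2H-pyran-2-yl}-3-oxobutanoate F12. Pd(OAc)2 as in step 10 gives 19.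

*Step 10.* The C4 enol silane may be protodesilylated before palladation, which would lose the regiochemical marker. The palladium hydride released in the elimination may also isomerise the 1,1-disubstituted alkene of the side chain.

The fallback sets out from 17 and comes back at 19 without palladium. PhSeCl (1 equiv, CH2Cl2, −78 °C) selenenylates the more electron-rich enol silane at C4a. Aqueous work-up gives methyl 4-(tert-butyldimethylsilyloxy)-4-{(6S)-6-[3-(3-methylbut-3-enyl)-4-(triisopropylsilyloxy)phenyl]-4-oxo-3-(phenylselanyl)tetrahydropyran-2-yl}-3-oxobutanoate F13. H2O2/pyridine (CH2Cl2, 0 °C) oxidises it to the corresponding selenoxide F14. Syn elimination of F14 can only take H8a and should give 19.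

**Further compounds**
F1 | step 11 | (4-bromo-2-iodophenoxy)triisopropylsilane | CC(C)[Si](Oc1ccc(Br)cc1I)(C(C)C)C(C)C
F2 | step 11 | [4-bromo-2-(3-methylbut-3-enyl)phenoxy]triisopropylsilane | C=C(C)CCc1cc(Br)ccc1O[Si](C(C)C)(C(C)C)C(C)C
F3 | step 11 | triisopropyl[2-(3-methylbut-3-enyl)-4-(4,4,5,5-tetramethyl-1,3,2-dioxaborolan-2-yl)phenoxy]silane | C=C(C)CCc1cc(B2OC(C)(C)C(C)(C)O2)ccc1O[Si](C(C)C)(C(C)C)C(C)C
F4 | step 11 | [3-(3-methylbut-3-enyl)-4-(triisopropylsilyloxy)phenyl]boronic acid | C=C(C)CCc1cc(B(O)O)ccc1O[Si](C(C)C)(C(C)C)C(C)C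
F5 | step 11 | (E)-3-(dimethylamino)-1-(2-hydroxy-3,4,6-trimethoxyphenyl)prop-2-en-1-one | CN(C)/C=C/C(=O)c1c(O)c(OC)c(OC)cc1OC
F6 | step 11 | 5,7,8-trimethoxychromen-4-one | COc1cc(OC)c2c(=O)ccoc2c1OC
F7 | step 11 | 5,7,8-trihydroxychromen-4-one | O=c1ccoc2c(O)c(O)cc(O)c12
F8 | step 11 | 5,7,8-tris(tert-butyldimethylsilyloxy)chromen-4-one | CC(C)(C)[Si](C)(C)Oc1cc(O[Si](C)(C)C(C)(C)C)c2c(=O)ccoc2c1O[Si](C)(C)C(C)(C)C
F9 | step 11 | (2S)-5,7,8-tris(tert-butyldimethylsilyloxy)-2-[3-(3-methylbut-3-enyl)-4-(triisopropylsilyloxy)phenyl]chroman-4-one | C=C(C)CCc1cc([C@@H]2CC(=O)c3c(O[Si](C)(C)C(C)(C)C)cc(O[Si](C)(C)C(C)(C)C)c(O[Si](C)(C)C(C)(C)C)c3O2)ccc1O[Si](C(C)C)(C(C)C)C(C)C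
F10 | step 9 | (Z)-1,2-bis(tert-butyldimethylsilyloxy)ethene | CC(C)(C)[Si](C)(C)O/C=C\O[Si](C)(C)C(C)(C)C
F11 | step 9 | 2-(tert-butyldimethylsilyloxy)-2-{(6S)-4-(tert-butyldimethylsilyloxy)-6-[3-(3-methylbut-3-enyl)-4-(triisopropylsilyloxy)phenyl]-5,6-dihydro-2H-pyran-2-yl}acetaldehyde | C=C(C)CCc1cc([C@@H]2CC(O[Si](C)(C)C(C)(C)C)=CC(C(O[Si](C)(C)C(C)(C)C)C=O)O2)ccc1O[Si](C(C)C)(C(C)C)C(C)C
F12 | step 9 | methyl 4-(tert-butyldimethylsilyloxy)-4-{(6S)-4-(tert-butyldimethylsilyloxy)-6-[3-(3-methylbut-3-enyl)-4-(triisopropylsilyloxy)phenyl]-5,6-dihydro-2H-pyran-2-yl}-3-oxobutanoate | C=C(C)CCc1cc([C@@H]2CC(O[Si](C)(C)C(C)(C)C)=CC(C(O[Si](C)(C)C(C)(C)C)C(=O)CC(=O)OC)O2)ccc1O[Si](C(C)C)(C(C)C)C(C)C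
F13 | step 10 | methyl 4-(tert-butyldimethylsilyloxy)-4-{(6S)-6-[3-(3-methylbut-3-enyl)-4-(triisopropylsilyloxy)phenyl]-4-oxo-3-(phenylselanyl)tetrahydropyran-2-yl}-3-oxobutanoate | C=C(C)CCc1cc([C@@H]2CC(=O)C([Se]c3ccccc3)C(C(O[Si](C)(C)C(C)(C)C)C(=O)CC(=O)OC)O2)ccc1O[Si](C(C)C)(C(C)C)C(C)C
F14 | step 10 | selenoxide of F13 | C=C(C)CCc1cc([C@@H]2CC(=O)C([Se](=O)c3ccccc3)C(C(O[Si](C)(C)C(C)(C)C)C(=O)CC(=O)OC)O2)ccc1O[Si](C(C)C)(C(C)C)C(C)C
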